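**Retrosynthetic overview**
- The C2 stereocentre is set last: the target comes from a ring-A enol acetate (C2=C3) by face-selective hydrogenation, with the acetate already on C2.
- Both rings form in one operation: the bicyclic enol acetate comes from an acyclic tertiary propargylic acetate by a gold-catalysed 1,3-acyloxy shift and allene-initiated cation–olefin bicyclisation. C4–C5 closes ring A, then C9–C10 closes ring B; C5, C9 and C10 are set together and C7=C8 arises by proton loss.
- The propargylic acetate comes from allyl–alkynyl coupling of 12-bromofarnesyl acetate with 2-methylbut-3-yn-2-ol, then acetylation.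
- 12-Bromofarnesyl acetate comes from terminal allylic oxidation of (2E,6E)-farnesyl acetate, which supplies all three E-alkenes of the cyclisation substrate.

Reading of the target: (2S,5R,9R,10R)-labda-7,13E-diene-2,15-diyl diacetate, an ent-labdane. The 2-OAc (axial), C20 and the C9 side chain lie on one face and H-5 on the other. Labdane numbering is used for the ring compounds.

Assumption: the sense of induction of the chiral gold catalyst cannot be predicted with certainty; it is to be established on the first run.

**Step 1**
Reactants: 1 (2E,6E)-farnesyl acetate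
Product: 2 (2E,6E,10E)-12-hydroxyfarnesyl acetate
Conditions: SeO2 (0.3 equiv), t-BuOOH (3 equiv), salicylic acid (0.1 equiv), CH2Cl2, rt
Reagents that add atoms: selenium dioxide O=[Se]=O (oxygen carrier, catalytic); tert-butyl hydroperoxide CC(C)(C)OO (terminal oxidant)
Why: Catalytic Riley allylic oxidation (ene reaction, then [2,3]-sigmatropic shift) attacks the (E)-methyl of the most accessible, terminal trisubstituted alkene, so the new CH2OH is trans to the chain (10E).

**Step 2**
Reactants: 2 (2E,6E,10E)-12-hydroxyfarnesyl acetate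
Product: 3 (2E,6E,10E)-12-bromofarnesyl acetate
Conditions: CBr4, PPh3, CH2Cl2, 0 °C
Reagents that add atoms: carbon tetrabromide BrC(Br)(Br)Br
Why: Appel reaction; SN2 displacement at the primary allylic oxyphosphonium leaves the alkene geometry and the acetate untouched.

**Step 3**
Reactants: 3 (2E,6E,10E)-12-bromofarnesyl acetate; 4 2-methylbut-3-yn-2-ol
Product: 5 (2E,6E,10E)-15-hydroxy-3,7,11,15-tetramethylhexadeca-2,6,10-trien-13-yn-1-yl acetate
Conditions: CuI (20 mol %), K2CO3 (1.5 equiv), n-Bu4NBr (10 mol %), DMF, rt
Reagents that add atoms: none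
Why: Copper-acetylide alkynylation of an allylic halide; SN2 attack at the unhindered primary CH2Br gives the linear skipped 1,4-enyne with the E-alkene retained, and the carbonate base spares the acetate and the tertiary alcohol.

**Step 4**
Reactants: 5 (2E,6E,10E)-15-hydroxy-3,7,11,15-tetramethylhexadeca-2,6,10-trien-13-yn-1-yl acetate
Product: 6 (2E,6E,10E)-3,7,11,15-tetramethylhexadeca-2,6,10-trien-13-yne-1,15-diyl diacetate
Conditions: Ac2O, DMAP (0.2 equiv), pyridine, 40 °C
Reagents that add atoms: acetic anhydride CC(=O)OC(C)=O
Why: DMAP-catalysed acyl transfer acetylates the tertiary propargylic alcohol, which is only moderately hindered because of the linear alkyne.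

**Step 5**
Reactants: 6 (2E,6E,10E)-3,7,11,15-tetramethylhexadeca-2,6,10-trien-13-yne-1,15-diyl diacetate
Product: 8 (5R,9R,10S)-labda-2,7,13E-triene-2,15-diyl diacetate, via allenyl diacetate 7 (not isolated)
Conditions: DTBM-SEGPHOS(AuCl)2 (5 mol %; the antipode that gives 8), AgSbF6 (5 mol %), 4 Å molecular sieves, toluene, −20 °C to rt
Reagents that add atoms: none
Why: Proposed new method: cationic monovalent gold first effects the established [3,3] (1,3-)acyloxy shift of the tertiary propargylic acetate to the achiral allenyl acetate 7; the gold-bound C3=C4 π bond of 7 lies in the plane of the future ring, so the E-C5=C10 alkene attacks C4 anti to gold through a 6-endo chair (ring A); the tertiary C10 cation is captured by the E-C8=C9 alkene through a second chair (ring B; trans fusion and equatorial side chain by the Stork–Eschenmoser rule); the C8 cation loses the axial C7 proton to give the endocyclic C7=C8 alkene, and that proton cleaves the C3–Au bond to leave the C2 enol acetate; the C13=C14 alkene is deactivated by its allylic acetate and should stay out; the chiral digold bisphosphine selects which face of C5=C10 bonds and so sets C5, C9 and C10 together; the closest known reaction types are gold-catalysed 1,3-acyloxy migration to carboxyallenes, enantioselective gold-catalysed ene–allene cycloisomerisation and enantioselective gold-catalysed polyene cyclisation.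

**Step 6**
Reactants: 8 (5R,9R,10S)-labda-2,7,13E-triene-2,15-diyl diacetate
Product: 9 (2S,5R,9R,10R)-labda-7,13E-diene-2,15-diyl diacetate (target CNP0314870.1)
Conditions: [Rh(nbd)(dppb)]BF4 (5 mol %), H2 (30 bar), CH2Cl2, rt
Reagents that add atoms: none
Why: Chelation-assisted homogeneous hydrogenation of an enol ester by cationic monovalent rhodium (acetate carbonyl and C=C bind together, as in enamide hydrogenation) leaves unfunctionalised trisubstituted alkenes alone; H2 adds to the ring-A face anti to the two syn-axial methyl groups (C20 and the axial C4 methyl), which puts the acetoxy group axial and cis to C20 (2S).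

**Compound list**
1 | (2E,6E)-farnesyl acetate; (2E,6E)-3,7,11-trimethyldodeca-2,6,10-trien-1-yl acetate | CC(=O)OC/C=C(\C)CC/C=C(\C)CCC=C(C)C | starting material
2 | (2E,6E,10E)-12-hydroxy-3,7,11-trimethyldodeca-2,6,10-trien-1-yl acetate | CC(=O)OC/C=C(\C)CC/C=C(\C)CC/C=C(\C)CO | intermediate
3 | (2E,6E,10E)-12-bromo-3,7,11-trimethyldodeca-2,6,10-trien-1-yl acetate | CC(=O)OC/C=C(\C)CC/C=C(\C)CC/C=C(\C)CBr | intermediate
4 | 2-methylbut-3-yn-2-ol | CC(C)(O)C#C | starting material
5 | (2E,6E,10E)-15-hydroxy-3,7,11,15-tetramethylhexadeca-2,6,10-trien-13-yn-1-yl acetate | CC(=O)OC/C=C(\C)CC/C=C(\C)CC/C=C(\C)CC#CC(C)(C)O | intermediate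
6 | (2E,6E,10E)-3,7,11,15-tetramethylhexadeca-2,6,10-trien-13-yne-1,15-diyl diacetate | CC(=O)OC/C=C(\C)CC/C=C(\C)CC/C=C(\C)CC#CC(C)(C)OC(C)=O | intermediate
7 | (2E,6E,10E)-3,7,11,15-tetramethylhexadeca-2,6,10,13,14-pentaene-1,13-diyl diacetate (allenyl acetate, not isolated) | CC(=O)OC/C=C(\C)CC/C=C(\C)CC/C=C(\C)CC(OC(C)=O)=C=C(C)C | intermediate
8 | (5R,9R,10S)-labda-2,7,13E-triene-2,15-diyl diacetate; (4aR,8R,8aS)-8-[(3E)-5-acetyloxy-3-methylpent-3-en-1-yl]-4,4,7,8a-tetramethyl-1,4,4a,5,8,8a-hexahydronaphthalen-2-yl acetate | CC(=O)OC/C=C(\C)CC[C@@H]1C(C)=CC[C@@H]2C(C)(C)C=C(OC(C)=O)C[C@@]12C | intermediate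
9 | (2S,5R,9R,10R)-labda-7,13E-diene-2,15-diyl diacetate; (2S,4aR,8R,8aR)-8-[(3E)-5-acetyloxy-3-methylpent-3-en-1-yl]-4,4,7,8a-tetramethyl-1,2,3,4,4a,5,8,8a-octahydronaphthalen-2-yl acetate | CC(=O)OC/C=C(\C)CC[C@@H]1C(C)=CC[C@@H]2C(C)(C)C[C@H](OC(C)=O)C[C@@]12C | target

**Step count and risks**
Total steps: 6. Longest linear sequence: 6 (1 to 9; alkyne 4 is bought).

The three steps most likely to fail:

Step 5 (gold cascade). It is untested: it may stall at allene 7 or divert to a 2-acetoxy-1,3-diene, the ee may be low, and exocyclic 8(17)-alkene or tricyclic material may form. The fallback sets out from 6 and comes back at 9, replacing π-acid initiation by proton initiation at a carbonyl group. Hydrative Meyer–Schuster rearrangement of 6 (Ph3PAuNTf2 2 mol %, wet butan-2-one, rt) gives the conjugated enone (2E,6E,10E)-3,7,11,15-tetramethyl-13-oxohexadeca-2,6,10,14-tetraen-1-yl acetate F1. A strong chiral Brønsted acid, the N-triflylphosphoramide of 3,3'-bis(2,4,6-triisopropylphenyl)-BINOL (10 mol % of whichever enantiomer delivers the drawn configuration, CH2Cl2/(CF3)2CHOH, −40 °C), protonates the enone oxygen, and the polyene adds to the β-carbon in a conjugate-addition-initiated cation–olefin bicyclisation. This gives the ketone (5R,9R,10R)-2-oxolabda-7,13E-dien-15-yl acetate F2; if the ee is poor, racemic material made with CF3SO3H is resolved by preparative chiral HPLC. LiBH(s-Bu)3 in THF at −78 °C attacks C2 from the equatorial side, away from the two axial methyl groups, and gives the axial alcohol (2S,5R,9R,10R)-2-hydroxylabda-7,13E-dien-15-yl acetate F3. Ac2O, DMAP and pyridine then give 9, so step 6 is not needed.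

Step 6 (hydrogenation). The enol acetate is hindered by the neighbouring quaternary C4 and may not bind, or the side-chain allylic acetate alkene may be reduced as well. The fallback sets out from 8 and comes back at 9. K2CO3 in MeOH at rt removes both acetyl groups, the enol acetate unveiling the C2 ketone, to give the keto alcohol (5R,9R,10R)-15-hydroxylabda-7,13E-dien-2-one F4. LiBH(s-Bu)3 in THF at −78 °C reduces the ketone by equatorial attack to the axial alcohol, giving (2S,5R,9R,10R)-labda-7,13E-diene-2,15-diol F5. Ac2O, DMAP and pyridine acetylate both hydroxyl groups to give 9.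

Step 3 (allyl–alkynyl coupling). SN2' attack would give the branched isomer, the 10E geometry could erode, or the catalytic copper cycle could be sluggish. The fallback sets out from 3 and comes back at 5, using a Stille cross-coupling instead of copper-acetylide substitution. Alkynol 4 is C-stannylated with Bu3SnOMe (neat, 70 °C, methanol distilled off) to 2-methyl-4-(tributylstannyl)but-3-yn-2-ol F6. F6 is coupled with 3 under zerovalent palladium catalysis (Pd2(dba)3 2.5 mol %, P(2-furyl)3 10 mol %, THF, 50 °C); the π-allyl intermediate couples at its less substituted terminus with retention of the E-alkene and gives 5.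

**Further compounds**
F1 | step 5 | (2E,6E,10E)-3,7,11,15-tetramethyl-13-oxohexadeca-2,6,10,14-tetraen-1-yl acetate | CC(=O)OC/C=C(\C)CC/C=C(\C)CC/C=C(\C)CC(=O)C=C(C)C
F2 | step 5 | (5R,9R,10R)-2-oxolabda-7,13E-dien-15-yl acetate | CC(=O)OC/C=C(\C)CC[C@@H]1C(C)=CC[C@@H]2C(C)(C)CC(=O)C[C@@]12C
F3 | step 5 | (2S,5R,9R,10R)-2-hydroxylabda-7,13E-dien-15-yl acetate | CC(=O)OC/C=C(\C)CC[C@@H]1C(C)=CC[C@@H]2C(C)(C)C[C@H](O)C[C@@]12C
F4 | step 6 | (5R,9R,10R)-15-hydroxylabda-7,13E-dien-2-one | OC/C=C(\C)CC[C@@H]1C(C)=CC[C@@H]2C(C)(C)CC(=O)C[C@@]12C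
F5 | step 6 | (2S,5R,9R,10R)-labda-7,13E-diene-2,15-diol | OC/C=C(\C)CC[C@@H]1C(C)=CC[C@@H]2C(C)(C)C[C@H](O)C[C@@]12C
F6 | step 3 | 2-methyl-4-(tributylstannyl)but-3-yn-2-ol | CCCC[Sn](CCCC)(CCCC)C#CC(C)(C)O
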